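**Plan**

1. Numbering used throughout: C1 = diaryl methine, C2 and C3 = the two CH(CH2OH) carbons, C4 = benzylic CH2, ring A = fused arene C4a–C8a (C6–OH para to C8a, C7–OMe para to C4a), ring B = carbocycle C1–C4.
2. Retrosynthesis: both CH2OH groups come from CO2Me (C2/C3 = a succinate). Then cut C3–C4 (ring B, intramolecular Stobbe condensation onto a ring A aldehyde), C2–C3 (enolate/bromoacetate), C1–pendant aryl (rhodium-catalysed conjugate arylation) and C8a–C1 (Heck).
3. Forward: ring A is bought complete as 2-bromo-5-hydroxy-4-methoxybenzaldehyde (CHO = C4, Br on C8a). The chain C1–C2 is attached, C1 is arylated, C3 is added, and ring B is closed last through C3–C4; reduction and deprotection follow.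
4. Enabling feature: C4 is a benzylic carbon on ring A ortho to C8a, so it can enter as a non-enolisable aryl aldehyde. The C2 carboxyl sits 1,3 to the C4 aldolate oxygen and traps it as a bridged γ-lactone that can only open by E1cB from C3. This selects C3 over C2 and leaves a C2 carboxylate that shields C1.
5. Stereochemistry: C1 is set once by [RhCl(C2H4)2]2/(R)-BINAP. C2 and C3, both α to esters, are equilibrated to the all-equatorial 1,2-trans-2,3-trans diester before LiAlH4. Phenols are carried as benzyl ethers, the C4 aldehyde as a dioxolane.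

Key step: step 6

Assumption: the usual quadrant model for rhodium/BINAP additions to (E)-enoates is taken to hold for the ortho-substituted cinnamate 5, so that (R)-BINAP gives the (S) methine; if the sense were opposite, (S)-BINAP would be used with nothing else changed.

**Step 1**
Reactants: 1 2-bromo-5-hydroxy-4-methoxybenzaldehyde
Product: 2 5-(benzyloxy)-2-bromo-4-methoxybenzaldehyde
Conditions: BnBr, K2CO3, DMF, rt
Reagents that add atoms: benzyl bromide, BrCc1ccccc1
Why: Williamson etherification of the phenoxide protects the C6 oxygen as a benzyl ether that should survive every later step up to the final hydrogenolysis, and the aldehyde and aryl bromide are inert to carbonate.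

**Step 2**
Reactants: 2 5-(benzyloxy)-2-bromo-4-methoxybenzaldehyde
Product: 3 2-[5-(benzyloxy)-2-bromo-4-methoxyphenyl]-1,3-dioxolane
Conditions: HOCH2CH2OH, p-TsOH (cat.), toluene, reflux (Dean–Stark)
Reagents that add atoms: ethylene glycol, OCCO
Why: Acid-catalysed acetalisation with azeotropic removal of water masks the future C4 aldehyde against aryl-rhodium 1,2-addition and enolate chemistry.

**Step 3**
Reactants: 3 2-[5-(benzyloxy)-2-bromo-4-methoxyphenyl]-1,3-dioxolane; 4 methyl acrylate
Product: 5 methyl (2E)-3-[4-(benzyloxy)-2-(1,3-dioxolan-2-yl)-5-methoxyphenyl]prop-2-enoate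
Conditions: Pd(OAc)2 (5 mol %), P(o-tol)3 (10 mol %), Et3N, DMF, 100 °C
Reagents that add atoms: none
Why: Mizoroki–Heck reaction (oxidative addition of the aryl bromide to zerovalent palladium, syn-carbopalladation of the acrylate, syn-β-hydride elimination) should form the C8a–C1 bond and give the (E)-cinnamate, with the acetal stable to the basic medium.

**Step 4**
Reactants: 5 methyl (2E)-3-[4-(benzyloxy)-2-(1,3-dioxolan-2-yl)-5-methoxyphenyl]prop-2-enoate; 6 [4-(benzyloxy)-3-methoxyphenyl]boronic acid
Product: 7 methyl (3S)-3-[4-(benzyloxy)-2-(1,3-dioxolan-2-yl)-5-methoxyphenyl]-3-[4-(benzyloxy)-3-methoxyphenyl]propanoate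
Conditions: [RhCl(C2H4)2]2 (2.5 mol %), (R)-BINAP (5.5 mol %), KOH (0.3 equiv), 1,4-dioxane/H2O (10:1), 60 °C
Reagents that add atoms: none
Why: Hayashi–Miyaura asymmetric 1,4-addition (transmetallation of 6 to the monovalent rhodium hydroxide–BINAP complex, enantioface-selective insertion of the enoate into the Rh–aryl bond, protonolysis of the oxa-π-allyl rhodium) should set C1 as (S) under control of the (R)-BINAP quadrants, while the basic aqueous medium keeps the dioxolane closed.

**Step 5**
Reactants: 7 methyl (3S)-3-[4-(benzyloxy)-2-(1,3-dioxolan-2-yl)-5-methoxyphenyl]-3-[4-(benzyloxy)-3-methoxyphenyl]propanoate; 8 methyl bromoacetate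
Product: 10 dimethyl 2-{(S)-[4-(benzyloxy)-2-formyl-5-methoxyphenyl][4-(benzyloxy)-3-methoxyphenyl]methyl}butanedioate (C2 epimers), via acetal succinate 9 (not isolated)
Conditions: LiN(i-Pr)2, THF, −78 °C; BrCH2CO2Me, −78 → −20 °C; then 2 M HCl, THF, rt
Reagents that add atoms: water, O
Why: Ester enolate alkylation (SN2 on the bromoacetate at C2, the only α-position) installs C3 with its carboxyl carbon, the new C2 centre being formed as an epimer mixture that is re-equilibrated in step 8, and aqueous acid then hydrolyses the dioxolane to the C4 aldehyde without touching methyl esters or benzyl ethers.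

**Step 6**
Reactants: 10 dimethyl 2-{(S)-[4-(benzyloxy)-2-formyl-5-methoxyphenyl][4-(benzyloxy)-3-methoxyphenyl]methyl}butanedioate
Product: 13 (1S)-6-(benzyloxy)-1-[4-(benzyloxy)-3-methoxyphenyl]-7-methoxy-3-(methoxycarbonyl)-1,2-dihydronaphthalene-2-carboxylic acid (C2 epimers), via C4 aldolate 11 (not isolated), via bridged lactone ester 12 (not isolated)
Conditions: KOt-Bu (1.3 equiv), t-BuOH/THF, 0 °C → rt, argon; then 1 M HCl
Reagents that add atoms: none
Why: Reversible enolisation of the succinate lets the C3 ester enolate add to the non-enolisable ring A aldehyde (C4) to give aldolate 11; the C4 alkoxide, 1,3 to the C2 ester, acylates it to the bridged γ-lactone 12 with loss of methoxide, and E1cB deprotonation at C3 opens the lactone to the C3=C4 alkene and the C2 carboxylate. The closest known reaction is the Stobbe condensation of succinic esters with aromatic aldehydes, here run intramolecularly, and a bridged lactone of the same C2/C4 topology is known in the aryltetralin lignan series. Ring B closes by 6-exo-trig attack of the C3 enolate on the aldehyde carbon, and the lactone is a temporary second ring formed by 5-exo-trig acyl transfer and opened in the same flask. No permanent stereocentre is created: C3 and C4 end sp2, C2 stays epimerisable and is corrected in step 8, and C1 is untouched because its hydrogen is not acidic. The selectivity needed is C3 versus C2 as the nucleophile: aldol at C2 gives a five-membered ring whose C2 is quaternary and cannot undergo the E1cB step, so it should revert by retro-aldol, whereas only the C3 pathway ends irreversibly in a carboxylate. That carboxylate at C2 also switches off further deprotonation at C2, which should prevent double-bond migration and so protect the C1 configuration.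

**Step 7**
Reactants: 13 (1S)-6-(benzyloxy)-1-[4-(benzyloxy)-3-methoxyphenyl]-7-methoxy-3-(methoxycarbonyl)-1,2-dihydronaphthalene-2-carboxylic acid
Product: 14 dimethyl (1S)-6-(benzyloxy)-1-[4-(benzyloxy)-3-methoxyphenyl]-7-methoxy-1,2-dihydronaphthalene-2,3-dicarboxylate (C2 epimers)
Conditions: Me3SiCHN2, toluene/MeOH (4:1), 0 °C → rt
Reagents that add atoms: trimethylsilyldiazomethane, C[Si](C)(C)C=[N+]=[N-]
Why: O-methylation of the carboxylic acid by the diazoalkane (proton transfer, SN2 on the diazonium, methanolysis of the silyl group) proceeds without base, so the base-sensitive dihydronaphthalene diester is not exposed to enolising conditions.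

**Step 8**
Reactants: 14 dimethyl (1S)-6-(benzyloxy)-1-[4-(benzyloxy)-3-methoxyphenyl]-7-methoxy-1,2-dihydronaphthalene-2,3-dicarboxylate
Product: 16 dimethyl (1S,2R,3R)-6-(benzyloxy)-1-[4-(benzyloxy)-3-methoxyphenyl]-7-methoxy-1,2,3,4-tetrahydronaphthalene-2,3-dicarboxylate, via saturated diester epimer mixture 15 (not isolated)
Conditions: Mg turnings, MeOH, 0 °C → rt; then NaOMe, MeOH, 65 °C, argon
Reagents that add atoms: none
Why: Dissolving-metal conjugate reduction of the aryl-conjugated unsaturated ester by Mg in methanol saturates C3–C4, and methoxide-mediated epimerisation then equilibrates C2 and C3 through their ester enolates to the isomer with the C1 aryl and both esters equatorial (1,2-trans-2,3-trans), relayed from the fixed C1 centre.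

**Step 9**
Reactants: 16 dimethyl (1S,2R,3R)-6-(benzyloxy)-1-[4-(benzyloxy)-3-methoxyphenyl]-7-methoxy-1,2,3,4-tetrahydronaphthalene-2,3-dicarboxylate
Product: 17 [(1S,2R,3R)-6-(benzyloxy)-1-[4-(benzyloxy)-3-methoxyphenyl]-7-methoxy-1,2,3,4-tetrahydronaphthalene-2,3-diyl]dimethanol
Conditions: LiAlH4, THF, 0 °C → rt; aqueous NaOH work-up
Reagents that add atoms: none
Why: Hydride reduction of both methyl esters to primary alcohols is fast at low temperature and should leave the three stereocentres and the benzyl ethers unchanged.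

**Step 10**
Reactants: 17 [(1S,2R,3R)-6-(benzyloxy)-1-[4-(benzyloxy)-3-methoxyphenyl]-7-methoxy-1,2,3,4-tetrahydronaphthalene-2,3-diyl]dimethanol
Product: 18 (1S,2R,3R)-1-(4-hydroxy-3-methoxyphenyl)-2,3-bis(hydroxymethyl)-7-methoxy-1,2,3,4-tetrahydronaphthalen-6-ol (target)
Conditions: H2 (1 atm), Pd/C (10 %), EtOAc/MeOH, rt
Reagents that add atoms: none
Why: Catalytic hydrogenolysis of the two aryl benzyl ethers unmasks both phenols, and the C–C framework, the primary alcohols and the stereocentres are not affected.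

**Compound list**

1 | 2-bromo-5-hydroxy-4-methoxybenzaldehyde | O=Cc1cc(O)c(OC)cc1Br | starting material
2 | 5-(benzyloxy)-2-bromo-4-methoxybenzaldehyde | O=Cc1cc(OCc2ccccc2)c(OC)cc1Br | intermediate
3 | 2-[5-(benzyloxy)-2-bromo-4-methoxyphenyl]-1,3-dioxolane | Brc1cc(OC)c(OCc2ccccc2)cc1C1OCCO1 | intermediate
4 | methyl acrylate | C=CC(=O)OC | starting material
5 | methyl (2E)-3-[4-(benzyloxy)-2-(1,3-dioxolan-2-yl)-5-methoxyphenyl]prop-2-enoate | COC(=O)/C=C/c1cc(OC)c(OCc2ccccc2)cc1C1OCCO1 | intermediate
6 | [4-(benzyloxy)-3-methoxyphenyl]boronic acid | COc1cc(B(O)O)ccc1OCc1ccccc1 | starting material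
7 | methyl (3S)-3-[4-(benzyloxy)-2-(1,3-dioxolan-2-yl)-5-methoxyphenyl]-3-[4-(benzyloxy)-3-methoxyphenyl]propanoate | COc1cc([C@H](CC(=O)OC)c2cc(OC)c(OCc3ccccc3)cc2C2OCCO2)ccc1OCc1ccccc1 | intermediate
8 | methyl bromoacetate | COC(=O)CBr | starting material
9 | dimethyl 2-{(S)-[4-(benzyloxy)-2-(1,3-dioxolan-2-yl)-5-methoxyphenyl][4-(benzyloxy)-3-methoxyphenyl]methyl}butanedioate (C2 epimers; formed in the flask, not isolated) | COc1cc([C@H](C(CC(=O)OC)C(=O)OC)c2cc(OC)c(OCc3ccccc3)cc2C2OCCO2)ccc1OCc1ccccc1 | intermediate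
10 | dimethyl 2-{(S)-[4-(benzyloxy)-2-formyl-5-methoxyphenyl][4-(benzyloxy)-3-methoxyphenyl]methyl}butanedioate (C2 epimers) | COc1cc([C@H](C(CC(=O)OC)C(=O)OC)c2cc(OC)c(OCc3ccccc3)cc2C=O)ccc1OCc1ccccc1 | intermediate
11 | dimethyl (1S)-6-(benzyloxy)-1-[4-(benzyloxy)-3-methoxyphenyl]-4-hydroxy-7-methoxy-1,2,3,4-tetrahydronaphthalene-2,3-dicarboxylate, present as its potassium C4 alkoxide (not isolated) | COc1cc([C@H]2c3cc(OC)c(OCc4ccccc4)cc3C(O)C(C(=O)OC)C2C(=O)OC)ccc1OCc1ccccc1 | intermediate
12 | bridged γ-lactone of 11: C2 carbonyl esterified by the C4 oxygen, C3 methyl ester retained, (1S) (not isolated) | COc1cc([C@H]2c3cc(OC)c(OCc4ccccc4)cc3C3OC(=O)C2C3C(=O)OC)ccc1OCc1ccccc1 | intermediate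
13 | (1S)-6-(benzyloxy)-1-[4-(benzyloxy)-3-methoxyphenyl]-7-methoxy-3-(methoxycarbonyl)-1,2-dihydronaphthalene-2-carboxylic acid (C2 epimers) | COc1cc([C@H]2c3cc(OC)c(OCc4ccccc4)cc3C=C(C(=O)OC)C2C(=O)O)ccc1OCc1ccccc1 | intermediate
14 | dimethyl (1S)-6-(benzyloxy)-1-[4-(benzyloxy)-3-methoxyphenyl]-7-methoxy-1,2-dihydronaphthalene-2,3-dicarboxylate (C2 epimers) | COc1cc([C@H]2c3cc(OC)c(OCc4ccccc4)cc3C=C(C(=O)OC)C2C(=O)OC)ccc1OCc1ccccc1 | intermediate
15 | dimethyl (1S)-6-(benzyloxy)-1-[4-(benzyloxy)-3-methoxyphenyl]-7-methoxy-1,2,3,4-tetrahydronaphthalene-2,3-dicarboxylate (C2/C3 epimer mixture; not isolated) | COc1cc([C@H]2c3cc(OC)c(OCc4ccccc4)cc3CC(C(=O)OC)C2C(=O)OC)ccc1OCc1ccccc1 | intermediate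
16 | dimethyl (1S,2R,3R)-6-(benzyloxy)-1-[4-(benzyloxy)-3-methoxyphenyl]-7-methoxy-1,2,3,4-tetrahydronaphthalene-2,3-dicarboxylate | COc1cc([C@H]2c3cc(OC)c(OCc4ccccc4)cc3C[C@@H](C(=O)OC)[C@@H]2C(=O)OC)ccc1OCc1ccccc1 | intermediate
17 | [(1S,2R,3R)-6-(benzyloxy)-1-[4-(benzyloxy)-3-methoxyphenyl]-7-methoxy-1,2,3,4-tetrahydronaphthalene-2,3-diyl]dimethanol | COc1cc([C@H]2c3cc(OC)c(OCc4ccccc4)cc3C[C@@H](CO)[C@@H]2CO)ccc1OCc1ccccc1 | intermediate
18 | (1S,2R,3R)-1-(4-hydroxy-3-methoxyphenyl)-2,3-bis(hydroxymethyl)-7-methoxy-1,2,3,4-tetrahydronaphthalen-6-ol | COc1cc([C@H]2c3cc(OC)c(O)cc3C[C@@H](CO)[C@@H]2CO)ccc1O | target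

**Count and risks**

Total steps: 10. Longest linear sequence: 10 steps (from 1).

Steps most likely to fail:

Step 6 (key step). The closure may divert through the C2 enolate into the five-membered aldol, held as its fused lactone if that reopens too slowly. The dihydronaphthalene may also suffer base-induced double-bond migration or air oxidation to the naphthalene. The fallback closes the same bond by alkylation instead of condensation and sets out from 10. NaBH4 (MeOH, 0 °C) reduces the aldehyde to the benzylic alcohol F1. CBr4/PPh3 (CH2Cl2, 0 °C) converts it into the benzylic bromide F2. LiN(SiMe3)2 (THF, −78 → 0 °C) deprotonates the less hindered C3 methylene, and 6-exo-tet displacement should give the saturated diester 15. This comes back to the route at 15, at the NaOMe equilibration stage of step 8, so that step 7 and the Mg reduction drop out.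

Step 4. Insertion of the ortho-substituted cinnamate may be slow, so that protodeboronation of 6 consumes the aryl donor, or the face selectivity may be insufficient. The fallback moves stereocontrol from the catalyst to a covalently bound auxiliary and sets out from 5. LiOH (THF/H2O) gives the cinnamic acid F3. Pivaloyl chloride/Et3N (THF, −20 °C) gives the mixed pivalic anhydride F4, which acylates lithiated (4R)-4-phenyl-1,3-oxazolidin-2-one to the N-enoyl imide F5. The aryl Grignard reagent F6 (from 1-(benzyloxy)-4-bromo-2-methoxybenzene and Mg) is added with CuBr·SMe2 (THF, −40 °C). It should attack the chelated syn-s-cis imide on the face away from the 4-phenyl group and give the β,β-diaryl imide F7 with the (S) methine. MeOMgBr in MeOH (0 °C) then releases the methyl ester, coming back at 7.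

Step 8. In the basic Mg(OMe)2 medium the C3=C4 double bond may migrate into the C2–C3 position before electron transfer, which would make C1–H vinylogously acidic and erode the C1 configuration; reduction may also be incomplete. The fallback replaces the dissolving-metal step by neutral hydrogenation and reorders the end-game, setting out from 14. H2 over Pd/C (EtOAc/MeOH, rt) saturates the alkene and removes both benzyl groups, giving the phenolic saturated diester F8 as an epimer mixture. NaOMe in MeOH (65 °C, argon) equilibrates it to the all-trans phenolic diester F9. LiAlH4 (THF) reduces F9 directly, coming back at 18, so that step 10 drops out.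

**Further compounds**

F1 | step 6 | dimethyl 2-{(S)-[4-(benzyloxy)-2-(hydroxymethyl)-5-methoxyphenyl][4-(benzyloxy)-3-methoxyphenyl]methyl}butanedioate | COc1cc([C@H](C(CC(=O)OC)C(=O)OC)c2cc(OC)c(OCc3ccccc3)cc2CO)ccc1OCc1ccccc1
F2 | step 6 | dimethyl 2-{(S)-[4-(benzyloxy)-2-(bromomethyl)-5-methoxyphenyl][4-(benzyloxy)-3-methoxyphenyl]methyl}butanedioate | COc1cc([C@H](C(CC(=O)OC)C(=O)OC)c2cc(OC)c(OCc3ccccc3)cc2CBr)ccc1OCc1ccccc1
F3 | step 4 | (2E)-3-[4-(benzyloxy)-2-(1,3-dioxolan-2-yl)-5-methoxyphenyl]prop-2-enoic acid | OC(=O)/C=C/c1cc(OC)c(OCc2ccccc2)cc1C1OCCO1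
F4 | step 4 | mixed anhydride of F3 with pivalic acid | CC(C)(C)C(=O)OC(=O)/C=C/c1cc(OC)c(OCc2ccccc2)cc1C1OCCO1
F5 | step 4 | (4R)-3-{(2E)-3-[4-(benzyloxy)-2-(1,3-dioxolan-2-yl)-5-methoxyphenyl]prop-2-enoyl}-4-phenyl-1,3-oxazolidin-2-one | O=C(/C=C/c1cc(OC)c(OCc2ccccc2)cc1C1OCCO1)N1C(=O)OC[C@H]1c1ccccc1
F6 | step 4 | [4-(benzyloxy)-3-methoxyphenyl]magnesium bromide | COc1cc([Mg]Br)ccc1OCc1ccccc1
F7 | step 4 | (4R)-3-{(3S)-3-[4-(benzyloxy)-2-(1,3-dioxolan-2-yl)-5-methoxyphenyl]-3-[4-(benzyloxy)-3-methoxyphenyl]propanoyl}-4-phenyl-1,3-oxazolidin-2-one | COc1cc([C@H](CC(=O)N2C(=O)OC[C@H]2c2ccccc2)c2cc(OC)c(OCc3ccccc3)cc2C2OCCO2)ccc1OCc1ccccc1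
F8 | step 8 | dimethyl (1S)-6-hydroxy-1-(4-hydroxy-3-methoxyphenyl)-7-methoxy-1,2,3,4-tetrahydronaphthalene-2,3-dicarboxylate (C2/C3 epimer mixture) | COc1cc([C@H]2c3cc(OC)c(O)cc3CC(C(=O)OC)C2C(=O)OC)ccc1O
F9 | step 8 | dimethyl (1S,2R,3R)-6-hydroxy-1-(4-hydroxy-3-methoxyphenyl)-7-methoxy-1,2,3,4-tetrahydronaphthalene-2,3-dicarboxylate | COc1cc([C@H]2c3cc(OC)c(O)cc3C[C@@H](C(=O)OC)[C@@H]2C(=O)OC)ccc1O
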